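## Retrosynthetic overview

1. Target 16 ⇐ macrocyclic Δ1(15)-butenolide 13. C1–H and the exocyclic CH2 (C17) come last, by conjugate hydrosilylation and aminomethylation; hydride adds anti to the C13 branch and gives the cis-lactone.
2. 14-membered ring ⇐ C13–C14 bond, by intramolecular vinylogous Mukaiyama aldol of a 2-silyloxyfuran onto the (12S)-α-methyl aldehyde. This sets C13 and C14.
3. Oxolane, C3/C4/C7/C8 and the tertiary 8-OAc ⇐ one acetolysis cascade of a (3R,4R,7R,8R)-bis-epoxide, made by one double Shi epoxidation of an E,E-1,5-diene.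
4. C12 ⇐ Riley oxidation then Noyori hydrogenation of the farnesyl terminus. Butenolide ⇐ 3-alkylfuran + singlet oxygen.
5. 19 of the 20 skeletal carbons ⇐ (E,E)-farnesyl bromide + 3-bromofuran. Ring order: lactone precursor (furan, step 1) → oxolane (step 7) → 14-membered carbocycle (step 10).

**Numbering (cembrane):** C1 ring-fusion CH, C2 CH2, C3 CHOH, C4 C(Me)–O, C7 CH–O, C8 C(Me)OAc, C12 CHMe, C13 CHOAc, C14 CH–O(lactone), C15/C16/C17 = α-C/C=O/=CH2. The target is 1S,3R,4S,7R,8S,12S,13R,14R, with a cis-oxolane and a cis-fused lactone.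

**Assumption:** Ru–BINAP is taken to attack the E-2-methylallylic alcohol on the same enantioface as it attacks geraniol. If the sense is reversed, (R)-BINAP is used and nothing else changes.

## Route

**Step 1**
- Reactants: 1 (2E,6E)-farnesyl bromide; 2 3-bromofuran
- Product: 3, 3-[(2E,6E)-3,7,11-trimethyldodeca-2,6,10-trienyl]furan
- Conditions: 2, n-BuLi, THF, −78 °C; ZnCl2, → 0 °C; then 1, Pd(PPh3)4 (3 mol %), THF, 0 °C → rt
- Reagents that add atoms: none
- Why: Negishi allyl–heteroaryl coupling, in which reductive elimination occurs at the unsubstituted allyl terminus with retention of the 2E geometry, and transmetalation to zinc prevents 3-lithio → 2-lithiofuran isomerisation.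

**Step 2**
- Reactants: 3
- Product: 4, (2E,6E,10E)-12-(furan-3-yl)-2,6,10-trimethyldodeca-2,6,10-trien-1-ol
- Conditions: SeO2 (0.3 equiv), t-BuOOH, salicylic acid (cat.), CH2Cl2, 0 °C; then NaBH4, MeOH, 0 °C
- Reagents that add atoms: selenium dioxide O=[Se]=O (O donor), re-oxidised by tert-butyl hydroperoxide CC(C)(C)OO
- Why: Riley allylic oxidation (ene/[2,3]) selects the E-methyl (C13) of the least hindered terminal alkene, 3-alkylfurans tolerate it, and NaBH4 returns any over-oxidised enal (a modest yield with recovered 3 is expected).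

**Step 3**
- Reactants: 4
- Product: 5, (2S,6E,10E)-12-(furan-3-yl)-2,6,10-trimethyldodeca-6,10-dien-1-ol
- Conditions: Ru(OAc)2[(S)-BINAP] (1 mol %), H2 (100 atm), MeOH, 20 °C
- Reagents that add atoms: none
- Why: Noyori hydroxyl-directed asymmetric hydrogenation reduces only the alkene chelated through the allylic OH, leaving the isolated alkenes and the furan untouched, and the geraniol-type facial sense sets C12 = S.

**Step 4**
- Reactants: 5
- Product: 6, 5-hydroxy-4-[(2E,6E,11S)-12-hydroxy-3,7,11-trimethyldodeca-2,6-dienyl]furan-2(5H)-one (C5 epimers)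
- Conditions: O2, hν, rose bengal, i-Pr2NEt, CH2Cl2, −78 °C
- Reagents that add atoms: dioxygen O=O
- Why: Singlet oxygen adds [4+2] to the furan far faster than it undergoes the ene reaction with trisubstituted alkenes at −78 °C, and in the Kornblum–DeLaMare-type fragmentation the hindered base removes the less hindered bridgehead H, which places C=O (C16) remote from the alkyl group and the hemiacetal at C14.

**Step 5**
- Reactants: 6
- Product: 7, 4-[(2E,6E,11S)-12-hydroxy-3,7,11-trimethyldodeca-2,6-dienyl]furan-2(5H)-one
- Conditions: NaBH4, EtOH, 0 °C; then 1 M HCl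
- Reagents that add atoms: none
- Why: Borohydride reduces the open aldehyde tautomer of the pseudo-acid and acid relactonises it, while the β-substituted enoate resists 1,4-reduction.

**Step 6**
- Reactants: 7
- Product: 8, 4-({(2R,3R)-3-[2-((2R,3R)-3-[(4S)-5-hydroxy-4-methylpentyl]-3-methyloxiran-2-yl)ethyl]-3-methyloxiran-2-yl}methyl)furan-2(5H)-one (3R,4R,7R,8R bis-epoxide)
- Conditions: D-fructose-derived Shi ketone (0.6 equiv), Oxone, K2CO3, Bu4NHSO4, MeCN–DMM/aq borate–EDTA buffer, 0 °C
- Reagents that add atoms: Oxone (potassium peroxymonosulfate) OOS(=O)(=O)[O-].[K+]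
- Why: Shi asymmetric epoxidation (spiro transition state) gives (R,R)-epoxides from both E-trisubstituted alkenes under catalyst control, and the electron-poor butenolide C=C is inert to the dioxirane.

**Step 7 (key step)**
- Reactants: 8
- Product: 9, 4-[(2R)-2-{(2S,5R)-5-[(2S,6S)-2-acetoxy-7-hydroxy-6-methylheptan-2-yl]-2-methyloxolan-2-yl}-2-hydroxyethyl]furan-2(5H)-one
- Conditions: AcOH–CH2Cl2 (1:4), CSA (5 mol %), −20 → 0 °C
- Reagents that add atoms: acetic acid CC(=O)O
- Why: Proposed new method: the head-to-tail bis-epoxide matches Markovnikov and Baldwin preferences in only one direction, so O7 (as the neighbouring epoxide oxygen via a bicyclic epoxonium, or as C7–OH after prior acetolysis) attacks tertiary C4 5-exo with inversion while AcOH attacks tertiary C8 with inversion, both orders converging on 3R,4S,7R,8S and delivering the cis-oxolane, the free 3-OH and the tertiary 8-OAc in one operation; the closest known reaction types are Brønsted-acid 5-exo epoxide-opening cascades of terpenoid polyepoxides and acid-catalysed acetolysis of trisubstituted epoxides at the tertiary carbon.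

**Step 8**
- Reactants: 9
- Product: 10, the C13 aldehyde of 9 ((2S)-2-methyl aldehyde, 3-OH free)
- Conditions: TEMPO (10 mol %), PhI(OAc)2, CH2Cl2, rt
- Reagents that add atoms: none
- Why: Oxoammonium (TEMPO/BAIB) oxidation is selective for the primary alcohol over the neopentyl-type secondary 3-OH and is mild enough to preserve C12.

**Step 9**
- Reactants: 10
- Product: 11, the 3-O-TBS ether of 10 with the butenolide converted to a 4-substituted 2-(tert-butyldimethylsilyloxy)furan (aldehyde intact)
- Conditions: TBSOTf (2.4 equiv), Et3N (5 equiv), CH2Cl2, −78 → 0 °C; rapid filtration through Et3N-deactivated silica, used at once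
- Reagents that add atoms: TBSOTf CC(C)(C)[Si](C)(C)OS(=O)(=O)C(F)(F)F
- Why: Under silyl triflate/amine soft enolisation, O-silylation of the alcohol and aromatisation-driven deprotonation at ring C14 are much faster than enol silylation of an α-branched aldehyde, so C12 is preserved.

**Step 10 (key step)**
- Reactants: 11
- Product: 12, (3R,4S,7R,8S,12S,13R,14R)-8-acetoxy-3-(TBSO)-4,7-epoxy-13-hydroxy-17-norcembr-1(15)-en-16,14-olide (macrocyclic butenolide)
- Conditions: syringe-pump addition of 11 (8 h) to BF3·OEt2 (10 equiv), CH2Cl2 (final 1 mM), −78 °C; aq NaHCO3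
- Reagents that add atoms: none
- Why: Proposed new method: the BF3-activated aldehyde is attacked by C5 (= C14) of the tethered silyloxyfuran, with high dilution and the cis-oxolane turn favouring the 14-membered closure, Felkin–Anh control by the C12 methyl giving 12,13-syn (13R) and the usual open antiperiplanar transition state giving 13,14-threo (14R), and no free base left to re-enolise C14; the closest known reaction types are the threo-selective intermolecular BF3-mediated vinylogous Mukaiyama aldol of 2-silyloxyfurans and intramolecular silylative aldol cyclisations of lactone aldehydes.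

**Step 11**
- Reactants: 12
- Product: 13, the 13-O-acetate of 12 (8,13-diacetate)
- Conditions: Ac2O, pyridine, DMAP (2 mol %), CH2Cl2, 0 °C
- Reagents that add atoms: acetic anhydride CC(=O)OC(C)=O
- Why: This is a standard acylation of the only free OH, and weak base at low temperature avoids C14 epimerisation and E1cB loss of acetate to a γ-ylidene butenolide.

**Step 12**
- Reactants: 13
- Product: 14, the (1S)-saturated cis-fused lactone bearing 15-CH2NMe2 (C15 epimers)
- Conditions: RhCl(PPh3)3 (5 mol %), Et3SiH, PhMe, 60 °C; evaporate; then CH2=NMe2+ I−, CH2Cl2, rt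
- Reagents that add atoms: Eschenmoser's salt C=[N+](C)C.[I-]
- Why: Rh-catalysed 1,4-hydrosilylation delivers H to C1 on the open butenolide face anti to the C13 branch (cis-lactone, 1S) and gives a regiodefined silyl ketene acetal without base, so both acetates survive before Mannich aminomethylation.

**Step 13**
- Reactants: 14
- Product: 15, the 3-O-TBS ether of the target
- Conditions: MeI, CH2Cl2, rt; then sat. aq NaHCO3
- Reagents that add atoms: none (MeI departs with NMe3)
- Why: Quaternisation followed by Hofmann-type E1cB elimination gives the α-methylene lactone under conditions too mild to touch the acetates or isomerise the alkene.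

**Step 14**
- Reactants: 15
- Product: 16, the target (CID10479028)
- Conditions: HF·pyridine, THF, 0 °C → rt
- Reagents that add atoms: none
- Why: Fluoride desilylation frees the 3-OH, and the acetates, the oxolane and the α-methylene lactone are stable to buffered HF.

## Compound list

| No. | Name | SMILES | Role |
|---|---|---|---|
| 1 | (2E,6E)-farnesyl bromide | `CC(C)=CCC/C(C)=C/CC/C(C)=C/CBr` | starting material |
| 2 | 3-bromofuran | `Brc1ccoc1` | starting material |
| 3 | 3-(E,E-farnesyl)furan | `CC(C)=CCC/C(C)=C/CC/C(C)=C/Cc1ccoc1` | intermediate |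
| 4 | terminal E-allylic alcohol | `OC/C(C)=C/CC/C(C)=C/CC/C(C)=C/Cc1ccoc1` | intermediate |
| 5 | (12S)-dihydro alcohol | `OC[C@@H](C)CCC/C(C)=C/CC/C(C)=C/Cc1ccoc1` | intermediate |
| 6 | γ-hydroxybutenolide | `OC[C@@H](C)CCC/C(C)=C/CC/C(C)=C/CC1=CC(=O)OC1O` | intermediate |
| 7 | β-substituted butenolide | `OC[C@@H](C)CCC/C(C)=C/CC/C(C)=C/CC1=CC(=O)OC1` | intermediate |
| 8 | (3R,4R,7R,8R)-bis-epoxide | `OC[C@@H](C)CCC[C@@]1(C)O[C@@H]1CC[C@@]2(C)O[C@@H]2CC3=CC(=O)OC3` | intermediate |
| 9 | oxolane diol 8-acetate | `OC[C@@H](C)CCC[C@](C)(OC(C)=O)[C@H]1CC[C@](C)(O1)[C@H](O)CC2=CC(=O)OC2` | intermediate |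
| 10 | C13 aldehyde | `O=C[C@@H](C)CCC[C@](C)(OC(C)=O)[C@H]1CC[C@](C)(O1)[C@H](O)CC2=CC(=O)OC2` | intermediate |
| 11 | 3-OTBS silyloxyfuran aldehyde | `O=C[C@@H](C)CCC[C@](C)(OC(C)=O)[C@H]1CC[C@](C)(O1)[C@H](O[Si](C)(C)C(C)(C)C)Cc2coc(O[Si](C)(C)C(C)(C)C)c2` | intermediate |
| 12 | macrocyclic butenolide, 13-OH | `O=C1O[C@H]2[C@H](O)[C@@H](C)CCC[C@](C)(OC(C)=O)[C@H]3CC[C@](C)(O3)[C@H](O[Si](C)(C)C(C)(C)C)CC2=C1` | intermediate |
| 13 | macrocyclic butenolide, 8,13-diacetate | `O=C1O[C@H]2[C@H](OC(C)=O)[C@@H](C)CCC[C@](C)(OC(C)=O)[C@H]3CC[C@](C)(O3)[C@H](O[Si](C)(C)C(C)(C)C)CC2=C1` | intermediate |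
| 14 | cis-lactone Mannich base | `CN(C)CC1C(=O)O[C@H]2[C@H](OC(C)=O)[C@@H](C)CCC[C@](C)(OC(C)=O)[C@H]3CC[C@](C)(O3)[C@H](O[Si](C)(C)C(C)(C)C)C[C@@H]12` | intermediate |
| 15 | 3-O-TBS target | `C=C1C(=O)O[C@H]2[C@H](OC(C)=O)[C@@H](C)CCC[C@](C)(OC(C)=O)[C@H]3CC[C@](C)(O3)[C@H](O[Si](C)(C)C(C)(C)C)C[C@@H]12` | intermediate |
| 16 | CID10479028 | `C=C1C(=O)O[C@H]2[C@H](OC(C)=O)[C@@H](C)CCC[C@](C)(OC(C)=O)[C@H]3CC[C@](C)(O3)[C@H](O)C[C@@H]12` | target |

## Step count

- Total steps: 14
- Longest linear sequence: 14 (fully linear from 1 and 2, with one protecting group)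

## Three steps most likely to fail

1. **Step 10, macrocyclising vinylogous Mukaiyama aldol.** The risks are oligomerisation, protodesilylation, and macrocyclic override of the Felkin and threo preferences.
   - Fallback: close the same C13–C14 bond reductively instead of by a polar aldol.
   - Omit step 5 and carry the γ-hydroxybutenolide, a masked C14 aldehyde, through as its methyl pseudo-ester.
   - Run a low-valent Ti or SmI2 pinacol macrocyclisation of the C13/C14 dialdehyde. The C14 alkoxide relactonises to 12, and the diastereomers are separated.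

2. **Step 7, acetate-terminated bis-epoxide cascade.** The risks are competing intermolecular acetolysis at C4, oxane formation, and SN1 leakage at C8.
   - Fallback: differentiate the two epoxides by chelation.
   - Start from (E,E)-farnesol. Install the 3,4-epoxide by Sharpless epoxidation (DET enantiomer as required for 3R,4R) while C2 is still a carbinol, and the 7,8-epoxide by Shi epoxidation.
   - Use Ti(OiPr)4/acetate to activate only the 2,3-epoxy-alcohol terminus for the O7 → C4 closure.
   - Convert the resulting C2,C3-diol to the terminal epoxide and form C1–C2 by opening it with a 3-furyl cuprate.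

3. **Step 12, hydrosilylation/aminomethylation of the hindered β,γ-disubstituted butenolide.**
   - Fallback: drop the silyl ketene acetal approach.
   - Hydrogenate 13 (H2, Rh/Al2O3; same exposed face) to the cis-lactone.
   - Install C17 by carboxylation with methyl magnesium carbonate, followed by decarboxylative methylenation (aq HCHO, Et2NH, then AcOH/NaOAc). This needs no strong amide base and so tolerates both acetates.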